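The route cuts ring C at C4–C4a, which divides the flavone into a ring A phenol and a ring B arylpropiolate joined through O1–C2. The key step exploits the substitution of ring A. The C8 methoxy group blocks one carbon ortho to O1. The other, C4a, is ortho to O1 and to the C5 oxygen and para to the C7 oxygen. One intramolecular Friedel–Crafts acylation therefore forms C4–C4a, closes ring C and fixes the 5,7,8-pattern without a regioisomer. Its precursor is a (Z)-3-aryloxy-3-arylacrylic acid whose three future phenols (C5, C7, C2') are benzyl ethers, so no hydroxyl meets the anhydride and one hydrogenolysis ends the route.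

Key step: step 9

Assumption: the three starting materials are catalogue compounds, and the base-catalysed addition of step 7 is taken to follow the usual anti course, so the Z ester is the main isomer. The target has no stereocentre.

Step 1
Reactants: 1 3,5-bis(benzyloxy)benzaldehyde
Product: 2 3,5-bis(benzyloxy)-2-bromobenzaldehyde
Conditions: NBS (1.0 equiv), MeCN, 0 °C to rt, dark
Reagents that add atoms: N-bromosuccinimide, O=C1CCC(=O)N1Br
Why: Electrophilic aromatic bromination, which on 3,5-dialkoxybenzaldehydes goes to C2 (equivalent to C6), ortho to one ether and para to the other, while C4 is wedged between both ethers; the polar solvent and darkness suppress benzylic radical bromination.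

Step 2
Reactants: 2 3,5-bis(benzyloxy)-2-bromobenzaldehyde
Product: 3 3,5-bis(benzyloxy)-2-methoxybenzaldehyde
Conditions: NaOMe (4 equiv), CuBr (0.15 equiv), MeOH/DMF, 100 °C
Reagents that add atoms: sodium methoxide, [Na+].[O-]C
Why: Ullmann-type copper-catalysed methoxylation of an aryl bromide, long used on bromobenzaldehydes: the ortho formyl group coordinates copper and activates the C–Br bond, methoxide is small enough for the flanked position, the benzyl ethers are inert to it, and the aldehyde has no α-hydrogen and is shielded as its hemiacetal anion.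

Step 3
Reactants: 3 3,5-bis(benzyloxy)-2-methoxybenzaldehyde
Product: 5 3,5-bis(benzyloxy)-2-methoxyphenol, via aryl formate 4 (not isolated)
Conditions: mCPBA (1.3 equiv), CH2Cl2, 0 °C to rt; then K2CO3 (0.2 equiv), MeOH, rt, N2
Reagents that add atoms: 3-chloroperoxybenzoic acid, O=C(OO)c1cccc(Cl)c1
Why: Baeyer–Villiger oxidation of an ortho-alkoxybenzaldehyde (Dakin-type outcome): the ortho methoxy group favours aryl over hydride migration, the formate is less oxidisable than the free phenol while peracid is present, and catalytic carbonate in methanol then frees the single hydroxyl that becomes O1.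

Step 4
Reactants: 6 3,4-dimethoxyphenol
Product: 7 4-(benzyloxy)-1,2-dimethoxybenzene
Conditions: BnBr (1.1 equiv), K2CO3, DMF, rt
Reagents that add atoms: benzyl bromide, BrCc1ccccc1
Why: Williamson ether synthesis on the only hydroxyl; a benzyl ether is chosen for the future 2'-oxygen because it withstands the basic steps 6 to 8 and leaves with the ring A benzyl groups in step 10, and masking before halogenation avoids oxidation of the electron-rich phenol.

Step 5
Reactants: 7 4-(benzyloxy)-1,2-dimethoxybenzene
Product: 8 1-(benzyloxy)-2-iodo-4,5-dimethoxybenzene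
Conditions: NIS (1.05 equiv), CF3CO2H (0.1 equiv), MeCN, 0 °C to rt
Reagents that add atoms: N-iodosuccinimide, O=C1CCC(=O)N1I
Why: Electrophilic aromatic iodination of a 1,2,4-trialkoxybenzene, which reacts at the carbon ortho to the benzyloxy group and para to a methoxy group, the only doubly activated position not wedged between two oxygens.

Step 6
Reactants: 8 1-(benzyloxy)-2-iodo-4,5-dimethoxybenzene; 9 methyl propiolate
Product: 10 methyl 3-[2-(benzyloxy)-4,5-dimethoxyphenyl]prop-2-ynoate
Conditions: PdCl2(PPh3)2 (3 mol %), CuI (6 mol %), K2CO3 (2 equiv), THF, 65 °C, 9 (3 equiv) added in portions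
Reagents that add atoms: none
Why: Sonogashira coupling run with an inorganic base in place of an amine, the known remedy for propiolates because it removes aza-Michael addition and amine-induced oligomerisation of 9; the benzyl ether prevents the benzofuran closure a free ortho phenol would undergo.

Step 7
Reactants: 5 3,5-bis(benzyloxy)-2-methoxyphenol; 10 methyl 3-[2-(benzyloxy)-4,5-dimethoxyphenyl]prop-2-ynoate
Product: 11 methyl (Z)-3-[3,5-bis(benzyloxy)-2-methoxyphenoxy]-3-[2-(benzyloxy)-4,5-dimethoxyphenyl]prop-2-enoate
Conditions: Cs2CO3 (0.3 equiv), dry DMF, 60–80 °C, argon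
Reagents that add atoms: none
Why: Base-catalysed oxa-Michael addition (hydrophenoxylation) of a phenol to an arylpropiolate, the known entry to β-aryloxycinnamates: 5 has one hydroxyl so only one addition is possible, anti addition places the aryloxy group and the ester on the same side (Z), and the substoichiometric base leaves free phenol to protonate the allenolate before it equilibrates; any E isomer is removed by chromatography.

Step 8
Reactants: 11 methyl (Z)-3-[3,5-bis(benzyloxy)-2-methoxyphenoxy]-3-[2-(benzyloxy)-4,5-dimethoxyphenyl]prop-2-enoate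
Product: 12 (Z)-3-[3,5-bis(benzyloxy)-2-methoxyphenoxy]-3-[2-(benzyloxy)-4,5-dimethoxyphenyl]prop-2-enoic acid
Conditions: LiOH (4 equiv), THF/H2O, 40 °C; then 1 M HCl, 0 °C, to pH 3
Reagents that add atoms: lithium hydroxide, [Li+].[OH-]
Why: Ester saponification by acyl–oxygen cleavage: every protecting group is a base-stable ether, the β-carbon carries two donors and is too poor an acceptor for hydroxide to expel the aryloxide, the double-bond geometry is untouched, and cold, brief acidification avoids protodecarboxylation of the electron-rich acrylic acid.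

Step 9
Reactants: 12 (Z)-3-[3,5-bis(benzyloxy)-2-methoxyphenoxy]-3-[2-(benzyloxy)-4,5-dimethoxyphenyl]prop-2-enoic acid
Product: 14 5,7-bis(benzyloxy)-2-[2-(benzyloxy)-4,5-dimethoxyphenyl]-8-methoxy-4H-chromen-4-one, via mixed trifluoroacetic anhydride 13 (not isolated)
Conditions: (CF3CO)2O (2 equiv), CH2Cl2 (0.03 M), 0 °C to rt
Reagents that add atoms: none
Why: Trifluoroacetic anhydride turns acid 12 into mixed anhydride 13, whose acyl carbon, an acylium equivalent stabilised by the β-aryloxy and β-aryl donors, is attacked by C4a of ring A; loss of the C4a proton rearomatises ring A and leaves the C4 carbonyl of the 4-pyranone. The closest known reaction type is the intramolecular Friedel–Crafts cyclisation of β-aryloxycinnamic acids to flavones, and anhydride activation of this kind is established for closing 2-aryloxybenzoic acids onto alkoxy-rich rings to give xanthones. Ring C closes as a six-membered ring by electrophilic aromatic substitution, formally a 6-exo-trig attack of C4a on the anhydride carbonyl, and no stereocentre is created. The step needs acylation at a ring A carbon and not at C6' or the 2'-oxygen of ring B: the Z geometry holds the acyl carbon beside the aryloxy ring, C8 is blocked by its methoxy group, and C4a is activated three times over (O1 and the 5-benzyloxy group ortho, the 7-benzyloxy group para), whereas C6' has one ortho donor and would have to close a strained indenone. Low temperature, high dilution and no acid beyond the trifluoroacetic acid released keep Z-to-E isomerisation, dealkylative lactonisation through the 2'-ether and intermolecular acylation slow relative to this closure. Because C7 carries a benzyl ether and not a free hydroxyl, no O-trifluoroacetylation can drain electron density from the position para to it; loss of the peri 5-benzyl group, should it occur, would be harmless since step 10 removes it anyway.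

Step 10
Reactants: 14 5,7-bis(benzyloxy)-2-[2-(benzyloxy)-4,5-dimethoxyphenyl]-8-methoxy-4H-chromen-4-one
Product: 15 5,7-dihydroxy-2-(2-hydroxy-4,5-dimethoxyphenyl)-8-methoxy-4H-chromen-4-one (target)
Conditions: H2 (1 atm), 10% Pd/C, THF/MeOH, rt
Reagents that add atoms: none
Why: Catalytic hydrogenolysis of three aryl benzyl ethers in one neutral operation; the C2=C3 bond is part of the conjugated 4-pyranone and normally survives 1 atm of hydrogen when the reaction is stopped at full debenzylation, and the absence of acid or base excludes Wessely–Moser-type migration of the 8-methoxy pattern and ring opening assisted by the 2'-hydroxyl.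

Compound list
1 | 3,5-bis(benzyloxy)benzaldehyde | O=Cc1cc(OCc2ccccc2)cc(OCc2ccccc2)c1 | starting material
2 | 3,5-bis(benzyloxy)-2-bromobenzaldehyde | O=Cc1cc(OCc2ccccc2)cc(OCc2ccccc2)c1Br | intermediate
3 | 3,5-bis(benzyloxy)-2-methoxybenzaldehyde | O=Cc1cc(OCc2ccccc2)cc(OCc2ccccc2)c1OC | intermediate
4 | 3,5-bis(benzyloxy)-2-methoxyphenyl formate | O=COc1cc(OCc2ccccc2)cc(OCc2ccccc2)c1OC | intermediate
5 | 3,5-bis(benzyloxy)-2-methoxyphenol | Oc1cc(OCc2ccccc2)cc(OCc2ccccc2)c1OC | intermediate
6 | 3,4-dimethoxyphenol | COc1ccc(O)cc1OC | starting material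
7 | 4-(benzyloxy)-1,2-dimethoxybenzene | COc1ccc(OCc2ccccc2)cc1OC | intermediate
8 | 1-(benzyloxy)-2-iodo-4,5-dimethoxybenzene | COc1cc(I)c(OCc2ccccc2)cc1OC | intermediate
9 | methyl propiolate (methyl prop-2-ynoate) | C#CC(=O)OC | starting material
10 | methyl 3-[2-(benzyloxy)-4,5-dimethoxyphenyl]prop-2-ynoate | COC(=O)C#Cc1cc(OC)c(OC)cc1OCc1ccccc1 | intermediate
11 | methyl (Z)-3-[3,5-bis(benzyloxy)-2-methoxyphenoxy]-3-[2-(benzyloxy)-4,5-dimethoxyphenyl]prop-2-enoate | COC(=O)/C=C(\Oc1cc(OCc2ccccc2)cc(OCc2ccccc2)c1OC)c1cc(OC)c(OC)cc1OCc1ccccc1 | intermediate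
12 | (Z)-3-[3,5-bis(benzyloxy)-2-methoxyphenoxy]-3-[2-(benzyloxy)-4,5-dimethoxyphenyl]prop-2-enoic acid | OC(=O)/C=C(\Oc1cc(OCc2ccccc2)cc(OCc2ccccc2)c1OC)c1cc(OC)c(OC)cc1OCc1ccccc1 | intermediate
13 | (Z)-3-[3,5-bis(benzyloxy)-2-methoxyphenoxy]-3-[2-(benzyloxy)-4,5-dimethoxyphenyl]prop-2-enoic trifluoroacetic anhydride | FC(F)(F)C(=O)OC(=O)/C=C(\Oc1cc(OCc2ccccc2)cc(OCc2ccccc2)c1OC)c1cc(OC)c(OC)cc1OCc1ccccc1 | intermediate
14 | 5,7-bis(benzyloxy)-2-[2-(benzyloxy)-4,5-dimethoxyphenyl]-8-methoxy-4H-chromen-4-one | COc1cc(OCc2ccccc2)c(-c2cc(=O)c3c(OCc4ccccc4)cc(OCc4ccccc4)c(OC)c3o2)cc1OC | intermediate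
15 | 5,7-dihydroxy-2-(2-hydroxy-4,5-dimethoxyphenyl)-8-methoxy-4H-chromen-4-one | COc1cc(O)c(-c2cc(=O)c3c(O)cc(O)c(OC)c3o2)cc1OC | target

Total step count: 10. Longest linear sequence: 7 steps (1, 2, 3, 7, 8, 9, 10 or 4, 5, 6, 7, 8, 9, 10).

Steps most likely to fail

**Step 9.**
- What may go wrong: acid-induced Z-to-E isomerisation of the activated acid, followed by capture of the acyl group by the 2'-ether oxygen with loss of its benzyl group. Intermolecular trifluoroacetylation of ring A could also outrun a slow closure.
- Fallback: the acylium equivalent is replaced by an amide-derived iminium electrophile under buffered conditions, a Vilsmeier–Haack-type cyclisation. It sets out from 12.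
- Coupling with dimethylamine hydrochloride (EDC·HCl, HOBt, iPr2NEt, CH2Cl2) should give the (Z)-N,N-dimethylacrylamide F1.
- (CF3SO2)2O and 2-chloropyridine in CH2Cl2 at −78 °C convert it into the O-triflyl iminium triflate F2.
- On warming to 0 °C, C4a attacks this species without free acid, so protonation of the double bond, the path to the E isomer, is shut off. This gives the 4-(dimethylamino)chromenylium triflate F3.
- Warm aqueous NaHCO3/THF hydrolyses it, and the fallback comes back to the route at 14.

**Step 7.**
- What may go wrong: sluggish addition to a hindered β-carbon that carries an electron-rich aryl group. Reversible addition at the temperature then needed would also erode the Z/E control.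
- Fallback: the geometry is set first in a vinyl iodide. It sets out from 10.
- Anti hydroiodination (NaI, AcOH, 80 °C) should give methyl (Z)-3-[2-(benzyloxy)-4,5-dimethoxyphenyl]-3-iodoprop-2-enoate F4, with iodine and ester cis.
- Copper-catalysed vinylic C–O coupling with 5 (CuI, N,N-dimethylglycine, Cs2CO3, dioxane, 70 °C) proceeds with retention, as does the uncatalysed addition–elimination. The fallback comes back to the route at 11.

**Step 6.**
- What may go wrong: base-induced oligomerisation and oxidative homocoupling of the propiolate outrunning cross-coupling with an electron-rich, ortho-substituted aryl iodide.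
- Fallback: the alkyne is installed without the ester and carboxylated afterwards. It sets out from 8.
- Sonogashira coupling with trimethylsilylacetylene (PdCl2(PPh3)2, CuI, Et3N, THF, rt) should give the silylalkyne F5.
- K2CO3 in MeOH gives the terminal alkyne F6.
- n-BuLi in THF at −78 °C gives the lithium acetylide F7.
- Methyl chloroformate traps it, and the fallback comes back to the route at 10.

Further compounds
F1 | step 9 | (Z)-3-[3,5-bis(benzyloxy)-2-methoxyphenoxy]-3-[2-(benzyloxy)-4,5-dimethoxyphenyl]-N,N-dimethylprop-2-enamide | CN(C)C(=O)/C=C(\Oc1cc(OCc2ccccc2)cc(OCc2ccccc2)c1OC)c1cc(OC)c(OC)cc1OCc1ccccc1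
F2 | step 9 | O-triflyl iminium triflate of F1, (Z) | C[N+](C)=C(OS(=O)(=O)C(F)(F)F)/C=C(\Oc1cc(OCc2ccccc2)cc(OCc2ccccc2)c1OC)c1cc(OC)c(OC)cc1OCc1ccccc1.[O-]S(=O)(=O)C(F)(F)F
F3 | step 9 | 5,7-bis(benzyloxy)-2-[2-(benzyloxy)-4,5-dimethoxyphenyl]-4-(dimethylamino)-8-methoxychromenylium trifluoromethanesulfonate | C[N+](C)=C1C=C(c2cc(OC)c(OC)cc2OCc2ccccc2)Oc2c(OC)c(OCc3ccccc3)cc(OCc3ccccc3)c12.[O-]S(=O)(=O)C(F)(F)F
F4 | step 7 | methyl (Z)-3-[2-(benzyloxy)-4,5-dimethoxyphenyl]-3-iodoprop-2-enoate | COC(=O)/C=C(\I)c1cc(OC)c(OC)cc1OCc1ccccc1
F5 | step 6 | {[2-(benzyloxy)-4,5-dimethoxyphenyl]ethynyl}trimethylsilane | C[Si](C)(C)C#Cc1cc(OC)c(OC)cc1OCc1ccccc1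
F6 | step 6 | 1-(benzyloxy)-2-ethynyl-4,5-dimethoxybenzene | C#Cc1cc(OC)c(OC)cc1OCc1ccccc1
F7 | step 6 | lithium [2-(benzyloxy)-4,5-dimethoxyphenyl]acetylide | [Li]C#Cc1cc(OC)c(OC)cc1OCc1ccccc1
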